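(All runs are calculated with constants of no real substance; noise was put on by code.)

At 30 h, the time of reading, the flask should long have stopped, for elm and alder stand flat within scatter from 5.00 h and 8.00 h on.

| flask | starting complex | incoming ligand | leaving ligand | scavenger | remark | time |
|---|---|---|---|---|---|---|
| elm | 0.14 M | 0.080 M | 0.050 M | 0.12 M | run made earlier |  |
| alder | 0.22 M | 0.080 M | 0.050 M | 0.12 M | run made earlier |  |
| flask | 0.10 M | 0.0800 M | 0.0500 M | 0.120 M |  | 30 h |

| run | time / h | starting complex / % | complex with one exchanged / % |
|---|---|---|---|
| elm | 2.50 | 69.3 | 18.7 |
| elm | 5.00 | 63.5 | 20.3 |
| elm | 8.00 | 63.6 | 20.8 |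
| elm | 15.0 | 63.2 | 20.4 |
| elm | 30.0 | 62.6 | 21.0 |
| alder | 2.50 | 76.8 | 17.9 |
| alder | 8.00 | 73.3 | 18.1 |
| alder | 15.0 | 73.3 | 16.6 |
| alder | 20.0 | 72.8 | 17.8 |
| alder | 30.0 | 73.7 | 17.8 |

(standard deviation of a reading: 0.5 percentage points)

- part of the starting complex that has reacted at 30 h
- share of the unused incoming ligand that is free and not bound as idle adduct, at 30 h

- for leaving ligand the idle adduct is counted in
- the analysis behind the earlier runs scatters by 0.5 percentage points, standard deviation
- steps that have been proposed: leaving ligand + incoming ligand <-> idle adduct; starting complex + incoming ligand -> leaving ligand + complex with one exchanged; scavenger + leaving ligand -> scavenged by-product; complex with one exchanged + incoming ligand -> leaving ligand + complex with two exchanged; complex with two exchanged + incoming ligand -> leaving ligand + complex with three exchanged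
- the earlier runs do not show how much of incoming ligand is bound; that part of a forecast is a guess

The ligand moved onto complex can be counted in two ways. The first takes the charge of incoming ligand, 0.080 M in both runs. The second reads the plateaus, with means of 63.2 % starting complex and 20.6 % complex with one exchanged in elm, and 73.3 % and 17.6 % in alder, and books every further complex as twice exchanged. Alder then gives 0.0789 M, but elm gives less, 0.0741 M.

The idle adduct is an unlikely thief, since alder had the same charges of incoming ligand, leaving ligand and scavenger as elm and a smaller gap. The reading count is the likelier cheat: it undercounts complex with three exchanged, and elm offers more incoming ligand per complex. So the charge stands, and incoming ligand is the limiting reagent in elm and in alder.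

Each molecule of incoming ligand meets a fork, starting complex or an exchanged complex, and its chance of the first branch thins with the starting complex, so the loss is counted logarithmically. The capture number, the natural logarithm of charged over remaining starting complex per equivalent of incoming ligand, reads 0.802 in elm and 0.855 in alder, with mean 0.829. For the flask this reckoning gives 48.5 % reacted.

The forecast, a little lower, gives 47 % reacted and 5 % free: “So the stall is set by incoming ligand.”

The flask gives 48.4 % reacted and 22.4 % free, and the free share is where the forecast parts from it.

    leaving ligand + incoming ligand ⇌ idle adduct, settled at all times (K = 350 M⁻¹)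
    starting complex + incoming ligand → leaving ligand + complex with one exchanged (k = 0.0990 M⁻¹ min⁻¹)
    scavenger + leaving ligand → scavenged by-product (k = 5.80 M⁻¹ min⁻¹)
    complex with one exchanged + incoming ligand → leaving ligand + complex with two exchanged (k = 0.260 M⁻¹ min⁻¹)
    complex with two exchanged + incoming ligand → leaving ligand + complex with three exchanged (k = 0.0630 M⁻¹ min⁻¹)

The flask's capture number is 0.826. With twice the starting complex, the mean capture number gives 28.2 % reacted, and that flask stands at 28.9 %. In the flask, free incoming ligand is down to 0.231 % of its charge at 15.0 h and 0.017 % at 30 h, with scavenger at 0 %. The reacted part of the flask has come to rest, and a later reading makes no difference to it: at 300 h it reads 48.4 %. What still runs on in the flask is a trace: from 30 h to 300 h free incoming ligand goes to 0 % and idle adduct from 4.77 × 10⁻⁵ M to 0 M.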